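**Retrosynthetic overview**

1. The ten-membered carbocycle and the α-methylene lactone are formed last and together: intramolecular chromium-mediated allylation of a (Z)-enal (C6) by a 2-(bromomethyl)enoate (C7, C11–C13) forges C6–C7, and the C6 oxygen then lactonises.
2. The bridging 3(2H)-furanone (ring O, C3, C2, C1, C10) is made earlier by ring expansion of the oxirane (O, C9, C10) of an α,β-epoxy ynone: the oxirane oxygen adds to gold-activated C3, and acetic acid opens the resulting bicyclic epoxonium at C9, which also installs the C9 acetate.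
3. Enabling feature: the oxirane oxygen sits on quaternary C10, 1,5-related to the ynone β-carbon C3 through C1(=O)–C2≡C3, and the other oxirane carbon C9 is the only one open to SN2 attack; the oxygen can therefore only end up bridging C3 and C10, while C9 takes the nucleophile with inversion.
4. The epoxy ynone is assembled from (S)-glyceraldehyde acetonide (C7–C9), a propionate ylide (C1, C10, C14) and (Z)-3-methylpent-2-en-4-yn-1-ol (C2–C6, C15) by Wittig olefination, Sharpless epoxidation and acetylide addition; methyl propiolate later supplies C11–C13.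
5. Order of ring formation: oxirane, then furanone (from the oxirane), then ten-membered ring and lactone in one step.

Key step: step 8

Remark: locants C1–C15 follow germacrane numbering of the target (C1 ketone, C3–O–C10 ether bridge, C4=C5, C6–O lactone, C7–C11(=C13)–C12, C8 isovalerate, C9 acetate); (S)-glyceraldehyde acetonide is assumed to be commercially available like its enantiomer.

**Route**

Step 1
Reactants: 1 (2Z)-3-methylpent-2-en-4-yn-1-ol
Product: 2 tert-butyl{[(2Z)-3-methylpent-2-en-4-yn-1-yl]oxy}diphenylsilane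
Conditions: TBDPSCl, imidazole, CH2Cl2, 0 °C to rt
Reagents that add atoms: tert-butyl(chloro)diphenylsilane CC(C)(C)[Si](Cl)(c1ccccc1)c1ccccc1
Why: Standard silyl ether formation at the primary allylic alcohol; the bulky, weakly nucleophilic TBDPS ether is chosen so that this oxygen cannot compete for the gold-activated alkyne in step 8.

Step 2
Reactants: 3 (4S)-2,2-dimethyl-1,3-dioxolane-4-carbaldehyde; 4 ethyl 2-(triphenyl-λ5-phosphanylidene)propanoate
Product: 5 ethyl (2E)-3-[(4R)-2,2-dimethyl-1,3-dioxolan-4-yl]-2-methylprop-2-enoate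
Conditions: CH2Cl2, rt
Reagents that add atoms: none
Why: Wittig olefination with a stabilised ylide should give the (E)-trisubstituted enoate (C8 trans to C1) without touching the acetal stereocentre.

Step 3
Reactants: 5 ethyl (2E)-3-[(4R)-2,2-dimethyl-1,3-dioxolan-4-yl]-2-methylprop-2-enoate
Product: 6 (2E)-3-[(4R)-2,2-dimethyl-1,3-dioxolan-4-yl]-2-methylprop-2-en-1-ol
Conditions: iBu2AlH, CH2Cl2, −78 °C; aq. potassium sodium tartrate work-up
Reagents that add atoms: none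
Why: 1,2-Reduction of the enoate with iBu2AlH should give the allylic alcohol that directs the epoxidation.

Step 4
Reactants: 6 (2E)-3-[(4R)-2,2-dimethyl-1,3-dioxolan-4-yl]-2-methylprop-2-en-1-ol
Product: 7 {(2S,3S)-3-[(4S)-2,2-dimethyl-1,3-dioxolan-4-yl]-2-methyloxiran-2-yl}methanol
Conditions: Ti(OiPr)4 (10 mol %), L-(+)-diisopropyl tartrate (12 mol %), tBuOOH, 4 Å MS, CH2Cl2, −20 °C
Reagents that add atoms: tert-butyl hydroperoxide CC(C)(C)OO
Why: Sharpless asymmetric epoxidation with L-(+)-tartrate should give the (2S,3S)-oxirane of the (E)-2-methyl allylic alcohol under reagent control, which sets C9 and C10 (C10 is the later 10R centre once C1 is a carbonyl).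

Step 5
Reactants: 7 {(2S,3S)-3-[(4S)-2,2-dimethyl-1,3-dioxolan-4-yl]-2-methyloxiran-2-yl}methanol
Product: 8 (2R,3S)-3-[(4S)-2,2-dimethyl-1,3-dioxolan-4-yl]-2-methyloxirane-2-carbaldehyde
Conditions: Dess–Martin periodinane, pyridine, CH2Cl2, 0 °C
Reagents that add atoms: none
Why: Buffered Dess–Martin oxidation should give the epoxy aldehyde, whose α-carbon is quaternary and cannot epimerise.

Step 6
Reactants: 2 tert-butyl{[(2Z)-3-methylpent-2-en-4-yn-1-yl]oxy}diphenylsilane; 8 (2R,3S)-3-[(4S)-2,2-dimethyl-1,3-dioxolan-4-yl]-2-methyloxirane-2-carbaldehyde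
Product: 10 (4Z)-6-[(tert-butyldiphenylsilyl)oxy]-1-{(2S,3S)-3-[(4S)-2,2-dimethyl-1,3-dioxolan-4-yl]-2-methyloxiran-2-yl}-4-methylhex-4-en-2-yn-1-ol (mixture of C1 epimers), via lithium acetylide 9 (not isolated)
Conditions: 2, nBuLi, THF, −78 °C; then 8, −78 °C
Reagents that add atoms: none
Why: 1,2-Addition of the lithium acetylide to the aldehyde joins C1 to C2; both C1 epimers are carried on because C1 becomes a carbonyl in step 7.

Step 7
Reactants: 10 (4Z)-6-[(tert-butyldiphenylsilyl)oxy]-1-{(2S,3S)-3-[(4S)-2,2-dimethyl-1,3-dioxolan-4-yl]-2-methyloxiran-2-yl}-4-methylhex-4-en-2-yn-1-ol (mixture of C1 epimers)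
Product: 11 (4Z)-6-[(tert-butyldiphenylsilyl)oxy]-1-{(2R,3S)-3-[(4S)-2,2-dimethyl-1,3-dioxolan-4-yl]-2-methyloxiran-2-yl}-4-methylhex-4-en-2-yn-1-one
Conditions: Dess–Martin periodinane, pyridine, CH2Cl2, 0 °C to rt
Reagents that add atoms: none
Why: Dess–Martin oxidation of the propargylic alcohol should converge both C1 epimers on the α,β-epoxy ynone.

Step 8
Reactants: 11 (4Z)-6-[(tert-butyldiphenylsilyl)oxy]-1-{(2R,3S)-3-[(4S)-2,2-dimethyl-1,3-dioxolan-4-yl]-2-methyloxiran-2-yl}-4-methylhex-4-en-2-yn-1-one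
Product: 13 (R)-[(2R)-5-{(2Z)-4-[(tert-butyldiphenylsilyl)oxy]but-2-en-2-yl}-2-methyl-3-oxo-2,3-dihydrofuran-2-yl][(4S)-2,2-dimethyl-1,3-dioxolan-4-yl]methyl acetate, via vinylgold epoxonium salt 12 (not isolated)
Conditions: Ph3PAuNTf2 (5 mol %), AcOH (10 equiv), CH2Cl2, 0 °C to rt
Reagents that add atoms: acetic acid CC(=O)O
Why: Proposed new method: Ph3PAuNTf2 (monovalent gold) should π-activate the ynone, the oxirane oxygen on C10 should add anti to C3 to give the bicyclic vinylgold epoxonium 12, acetic acid should open this oxonium at C9, and protodeauration at C2 should release the furanone, so that the three-membered O–C9–C10 ring is expanded into the five-membered O–C10–C1–C2–C3 ring in one flask. The closest known reaction types are the gold-catalysed 5-endo-dig cyclisation of α'-hydroxy ynones to 3(2H)-furanones, gold-catalysed epoxide-opening/alkyne-cyclisation cascades of epoxy alkynes with oxygen nucleophiles, and epoxide-to-tetrahydrofuran ring expansions through epoxonium ions in haloetherification chemistry. Only the furanone is closed, by 5-endo-dig O-attack, and the oxirane is the ring that is given up. C10 never loses its C–O bond and keeps the 10R configuration from step 4, while C9 becomes 9R by backside (SN2) attack of acetic acid on the 9S oxirane carbon. The step needs opening at C9 rather than C10, which is secured because C10 is quaternary and α to the carbonyl, and it needs O-attack by the oxirane rather than by another oxygen, which is secured by the bulky silyl ether at C6 and by the acetal oxygens being unable to reach C3 or C9 through unstrained rings. If acid-promoted acetolysis of the oxirane comes first, the resulting 9-acetoxy-10-hydroxy ynone should cyclise under the same catalyst to the same product with the same configuration.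

Step 9
Reactants: 13 (R)-[(2R)-5-{(2Z)-4-[(tert-butyldiphenylsilyl)oxy]but-2-en-2-yl}-2-methyl-3-oxo-2,3-dihydrofuran-2-yl][(4S)-2,2-dimethyl-1,3-dioxolan-4-yl]methyl acetate
Product: 14 (1R,2S)-1-[(2R)-5-{(2Z)-4-[(tert-butyldiphenylsilyl)oxy]but-2-en-2-yl}-2-methyl-3-oxo-2,3-dihydrofuran-2-yl]-2,3-dihydroxypropyl acetate
Conditions: AcOH/H2O (4:1), 40 °C
Reagents that add atoms: none
Why: Acid hydrolysis of the terminal isopropylidene acetal should free the C7/C8 diol under conditions mild enough to keep the C9 acetate in place and the TBDPS ether intact.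

Step 10
Reactants: 14 (1R,2S)-1-[(2R)-5-{(2Z)-4-[(tert-butyldiphenylsilyl)oxy]but-2-en-2-yl}-2-methyl-3-oxo-2,3-dihydrofuran-2-yl]-2,3-dihydroxypropyl acetate
Product: 16 (2S,3R)-3-acetoxy-3-[(2R)-5-{(2Z)-4-[(tert-butyldiphenylsilyl)oxy]but-2-en-2-yl}-2-methyl-3-oxo-2,3-dihydrofuran-2-yl]-1-[(triethylsilyl)oxy]propan-2-yl 3-methylbutanoate, via primary triethylsilyl ether 15 (not isolated)
Conditions: Et3SiCl (1.05 equiv), imidazole, CH2Cl2, −40 °C; then 3-methylbutanoic anhydride, DMAP, pyridine, 0 °C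
Reagents that add atoms: chlorotriethylsilane CC[Si](Cl)(CC)CC; 3-methylbutanoic anhydride CC(C)CC(=O)OC(=O)CC(C)C
Why: Selective silylation of the primary hydroxyl followed in the same flask by DMAP-catalysed acylation should place the isovalerate on O8; low temperature and short exposure to base limit acetyl migration from O9.

Step 11
Reactants: 16 (2S,3R)-3-acetoxy-3-[(2R)-5-{(2Z)-4-[(tert-butyldiphenylsilyl)oxy]but-2-en-2-yl}-2-methyl-3-oxo-2,3-dihydrofuran-2-yl]-1-[(triethylsilyl)oxy]propan-2-yl 3-methylbutanoate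
Product: 17 (2S,3R)-3-acetoxy-3-[(2R)-5-{(2Z)-4-[(tert-butyldiphenylsilyl)oxy]but-2-en-2-yl}-2-methyl-3-oxo-2,3-dihydrofuran-2-yl]-1-hydroxypropan-2-yl 3-methylbutanoate
Conditions: PPTS, MeOH, 0 °C
Reagents that add atoms: none
Why: Mild acidic methanolysis should remove the primary triethylsilyl ether selectively in the presence of the TBDPS ether and the esters.

Step 12
Reactants: 17 (2S,3R)-3-acetoxy-3-[(2R)-5-{(2Z)-4-[(tert-butyldiphenylsilyl)oxy]but-2-en-2-yl}-2-methyl-3-oxo-2,3-dihydrofuran-2-yl]-1-hydroxypropan-2-yl 3-methylbutanoate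
Product: 18 (2R,3R)-3-acetoxy-3-[(2R)-5-{(2Z)-4-[(tert-butyldiphenylsilyl)oxy]but-2-en-2-yl}-2-methyl-3-oxo-2,3-dihydrofuran-2-yl]-1-oxopropan-2-yl 3-methylbutanoate
Conditions: Dess–Martin periodinane, pyridine, CH2Cl2, 0 °C
Reagents that add atoms: none
Why: Dess–Martin oxidation should give the α-acyloxy aldehyde (C7), which is used at once to avoid epimerisation at C8.

Step 13
Reactants: 18 (2R,3R)-3-acetoxy-3-[(2R)-5-{(2Z)-4-[(tert-butyldiphenylsilyl)oxy]but-2-en-2-yl}-2-methyl-3-oxo-2,3-dihydrofuran-2-yl]-1-oxopropan-2-yl 3-methylbutanoate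
Product: 19 methyl (4S,5R)-5-acetoxy-5-[(2R)-5-{(2Z)-4-[(tert-butyldiphenylsilyl)oxy]but-2-en-2-yl}-2-methyl-3-oxo-2,3-dihydrofuran-2-yl]-3-hydroxy-2-methylidene-4-[(3-methylbutanoyl)oxy]pentanoate (mixture of C3 epimers)
Conditions: methyl propiolate, iBu2AlH, NMO, THF, 0 °C; then 18, −78 to 0 °C
Reagents that add atoms: methyl propiolate C#CC(=O)OC
Why: Vinylalumination (the aluminium variant of the Morita–Baylis–Hillman reaction): the α-alumino acrylate from 1,4-hydroalumination of methyl propiolate should add to the aldehyde quickly and without base, so C8 is not epimerised, and the new carbinol centre (C7) is irrelevant because it becomes sp2 in step 16.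

Step 14
Reactants: 19 methyl (4S,5R)-5-acetoxy-5-[(2R)-5-{(2Z)-4-[(tert-butyldiphenylsilyl)oxy]but-2-en-2-yl}-2-methyl-3-oxo-2,3-dihydrofuran-2-yl]-3-hydroxy-2-methylidene-4-[(3-methylbutanoyl)oxy]pentanoate (mixture of C3 epimers)
Product: 20 methyl (4S,5R)-5-acetoxy-3-hydroxy-5-{(2R)-5-[(2Z)-4-hydroxybut-2-en-2-yl]-2-methyl-3-oxo-2,3-dihydrofuran-2-yl}-2-methylidene-4-[(3-methylbutanoyl)oxy]pentanoate (mixture of C3 epimers)
Conditions: HF·pyridine, pyridine, THF, 0 °C to rt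
Reagents that add atoms: none
Why: Buffered fluoride cleavage of the TBDPS ether is placed before the allylic bromide exists, so neither fluoride nor pyridine can alkylate.

Step 15
Reactants: 20 methyl (4S,5R)-5-acetoxy-3-hydroxy-5-{(2R)-5-[(2Z)-4-hydroxybut-2-en-2-yl]-2-methyl-3-oxo-2,3-dihydrofuran-2-yl}-2-methylidene-4-[(3-methylbutanoyl)oxy]pentanoate (mixture of C3 epimers)
Product: 21 methyl (4S,5R)-5-acetoxy-3-hydroxy-5-{(2R)-2-methyl-3-oxo-5-[(2Z)-4-oxobut-2-en-2-yl]-2,3-dihydrofuran-2-yl}-2-methylidene-4-[(3-methylbutanoyl)oxy]pentanoate (mixture of C3 epimers)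
Conditions: TEMPO (10 mol %), PhI(OAc)2, CH2Cl2, rt
Reagents that add atoms: none
Why: TEMPO/PhI(OAc)2 oxidation is selective for the primary allylic alcohol over the secondary Morita–Baylis–Hillman alcohol and mild enough to keep the (Z)-enal geometry.

Step 16
Reactants: 21 methyl (4S,5R)-5-acetoxy-3-hydroxy-5-{(2R)-2-methyl-3-oxo-5-[(2Z)-4-oxobut-2-en-2-yl]-2,3-dihydrofuran-2-yl}-2-methylidene-4-[(3-methylbutanoyl)oxy]pentanoate (mixture of C3 epimers)
Product: 22 methyl (2Z,4S,5R)-5-acetoxy-2-(bromomethyl)-5-{(2R)-2-methyl-3-oxo-5-[(2Z)-4-oxobut-2-en-2-yl]-2,3-dihydrofuran-2-yl}-4-[(3-methylbutanoyl)oxy]pent-2-enoate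
Conditions: NBS, Me2S, CH2Cl2, −20 to 0 °C
Reagents that add atoms: N-bromosuccinimide O=C1CCC(=O)N1Br
Why: NBS/Me2S should convert the Morita–Baylis–Hillman alcohol into the rearranged (Z)-2-(bromomethyl)enoate by SN2' displacement, the thermodynamically favoured isomer.

Step 17
Reactants: 22 methyl (2Z,4S,5R)-5-acetoxy-2-(bromomethyl)-5-{(2R)-2-methyl-3-oxo-5-[(2Z)-4-oxobut-2-en-2-yl]-2,3-dihydrofuran-2-yl}-4-[(3-methylbutanoyl)oxy]pent-2-enoate
Product: 25 (6R,7S,8S,9R,10R)-9-acetoxy-8-[(3-methylbutanoyl)oxy]-1-oxo-3,10-epoxygermacra-2,4(Z),11(13)-trien-12,6-olide (CNP0255553.1), via allylchromium dichloride 23 (not isolated), via ten-membered hydroxy ester 24 (not isolated)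
Conditions: CrCl2 (8 equiv), THF, rt, 2 mM (slow addition); then p-TsOH (cat.), CH2Cl2, rt
Reagents that add atoms: none
Why: CrCl2 (divalent chromium) should turn the allylic bromide into an allylchromium species that adds through C7 to the aldehyde only (intramolecular Nozaki–Hiyama-type allylation), closing the ten-membered ring, after which the C6 oxygen lactonises onto the methyl ester; the 6,7-anti (6R,7S, trans-lactone) relationship is expected from the chair-like transition state of the equilibrated γ-substituted allylchromium, the face of the allyl unit is set by the adjacent C8 stereocentre (allylic strain) within the furanone-anchored macrocyclic transition state, and the hindered vinylogous-ester carbonyl at C1 should not react.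

**Compound list**

1 | (2Z)-3-methylpent-2-en-4-yn-1-ol | OC/C=C(/C)C#C | starting material
2 | tert-butyl{[(2Z)-3-methylpent-2-en-4-yn-1-yl]oxy}diphenylsilane | CC(C)(C)[Si](OC/C=C(/C)C#C)(c1ccccc1)c1ccccc1 | intermediate
3 | (4S)-2,2-dimethyl-1,3-dioxolane-4-carbaldehyde, (S)-glyceraldehyde acetonide | O=C[C@@H]1COC(C)(C)O1 | starting material
4 | ethyl 2-(triphenyl-λ5-phosphanylidene)propanoate | CCOC(=O)C(C)=P(c1ccccc1)(c1ccccc1)c1ccccc1 | starting material
5 | ethyl (2E)-3-[(4R)-2,2-dimethyl-1,3-dioxolan-4-yl]-2-methylprop-2-enoate | CCOC(=O)/C(C)=C/[C@@H]1COC(C)(C)O1 | intermediate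
6 | (2E)-3-[(4R)-2,2-dimethyl-1,3-dioxolan-4-yl]-2-methylprop-2-en-1-ol | OC/C(C)=C/[C@@H]1COC(C)(C)O1 | intermediate
7 | {(2S,3S)-3-[(4S)-2,2-dimethyl-1,3-dioxolan-4-yl]-2-methyloxiran-2-yl}methanol | OC[C@]1(C)O[C@H]1[C@@H]2COC(C)(C)O2 | intermediate
8 | (2R,3S)-3-[(4S)-2,2-dimethyl-1,3-dioxolan-4-yl]-2-methyloxirane-2-carbaldehyde | O=C[C@]1(C)O[C@H]1[C@@H]2COC(C)(C)O2 | intermediate
9 | {(3Z)-5-[(tert-butyldiphenylsilyl)oxy]-3-methylpent-3-en-1-yn-1-yl}lithium (lithium acetylide of 2) | CC(C)(C)[Si](OC/C=C(/C)C#C[Li])(c1ccccc1)c1ccccc1 | intermediate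
10 | (4Z)-6-[(tert-butyldiphenylsilyl)oxy]-1-{(2S,3S)-3-[(4S)-2,2-dimethyl-1,3-dioxolan-4-yl]-2-methyloxiran-2-yl}-4-methylhex-4-en-2-yn-1-ol (mixture of C1 epimers) | CC(C)(C)[Si](OC/C=C(/C)C#CC(O)[C@]2(C)O[C@H]2[C@@H]3COC(C)(C)O3)(c1ccccc1)c1ccccc1 | intermediate
11 | (4Z)-6-[(tert-butyldiphenylsilyl)oxy]-1-{(2R,3S)-3-[(4S)-2,2-dimethyl-1,3-dioxolan-4-yl]-2-methyloxiran-2-yl}-4-methylhex-4-en-2-yn-1-one | CC(C)(C)[Si](OC/C=C(/C)C#CC(=O)[C@]2(C)O[C@H]2[C@@H]3COC(C)(C)O3)(c1ccccc1)c1ccccc1 | intermediate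
12 | vinylgold epoxonium salt: oxirane still fused to the new five-membered ring through a trivalent O+, Ph3PAu on C2, bis(trifluoromethanesulfonyl)imide counter-ion | CC(C)(C)[Si](OC/C=C(/C)C2=C([Au-][P+](c3ccccc3)(c3ccccc3)c3ccccc3)C(=O)[C@@]3(C)[C@H]([C@@H]4COC(C)(C)O4)[O+]23)(c1ccccc1)c1ccccc1.FC(F)(F)S(=O)(=O)[N-]S(=O)(=O)C(F)(F)F | intermediate
13 | (R)-[(2R)-5-{(2Z)-4-[(tert-butyldiphenylsilyl)oxy]but-2-en-2-yl}-2-methyl-3-oxo-2,3-dihydrofuran-2-yl][(4S)-2,2-dimethyl-1,3-dioxolan-4-yl]methyl acetate | CC(C)(C)[Si](OC/C=C(/C)C2=CC(=O)[C@](C)(O2)[C@H](OC(C)=O)[C@@H]3COC(C)(C)O3)(c1ccccc1)c1ccccc1 | intermediate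
14 | (1R,2S)-1-[(2R)-5-{(2Z)-4-[(tert-butyldiphenylsilyl)oxy]but-2-en-2-yl}-2-methyl-3-oxo-2,3-dihydrofuran-2-yl]-2,3-dihydroxypropyl acetate | CC(C)(C)[Si](OC/C=C(/C)C2=CC(=O)[C@](C)(O2)[C@H](OC(C)=O)[C@@H](O)CO)(c1ccccc1)c1ccccc1 | intermediate
15 | (1R,2S)-1-[(2R)-5-{(2Z)-4-[(tert-butyldiphenylsilyl)oxy]but-2-en-2-yl}-2-methyl-3-oxo-2,3-dihydrofuran-2-yl]-2-hydroxy-3-[(triethylsilyl)oxy]propyl acetate | CC(C)(C)[Si](OC/C=C(/C)C2=CC(=O)[C@](C)(O2)[C@H](OC(C)=O)[C@@H](O)CO[Si](CC)(CC)CC)(c1ccccc1)c1ccccc1 | intermediate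
16 | (2S,3R)-3-acetoxy-3-[(2R)-5-{(2Z)-4-[(tert-butyldiphenylsilyl)oxy]but-2-en-2-yl}-2-methyl-3-oxo-2,3-dihydrofuran-2-yl]-1-[(triethylsilyl)oxy]propan-2-yl 3-methylbutanoate | CC(C)(C)[Si](OC/C=C(/C)C2=CC(=O)[C@](C)(O2)[C@H](OC(C)=O)[C@@H](OC(=O)CC(C)C)CO[Si](CC)(CC)CC)(c1ccccc1)c1ccccc1 | intermediate
17 | (2S,3R)-3-acetoxy-3-[(2R)-5-{(2Z)-4-[(tert-butyldiphenylsilyl)oxy]but-2-en-2-yl}-2-methyl-3-oxo-2,3-dihydrofuran-2-yl]-1-hydroxypropan-2-yl 3-methylbutanoate | CC(C)(C)[Si](OC/C=C(/C)C2=CC(=O)[C@](C)(O2)[C@H](OC(C)=O)[C@@H](OC(=O)CC(C)C)CO)(c1ccccc1)c1ccccc1 | intermediate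
18 | (2R,3R)-3-acetoxy-3-[(2R)-5-{(2Z)-4-[(tert-butyldiphenylsilyl)oxy]but-2-en-2-yl}-2-methyl-3-oxo-2,3-dihydrofuran-2-yl]-1-oxopropan-2-yl 3-methylbutanoate | CC(C)(C)[Si](OC/C=C(/C)C2=CC(=O)[C@](C)(O2)[C@H](OC(C)=O)[C@@H](OC(=O)CC(C)C)C=O)(c1ccccc1)c1ccccc1 | intermediate
19 | methyl (4S,5R)-5-acetoxy-5-[(2R)-5-{(2Z)-4-[(tert-butyldiphenylsilyl)oxy]but-2-en-2-yl}-2-methyl-3-oxo-2,3-dihydrofuran-2-yl]-3-hydroxy-2-methylidene-4-[(3-methylbutanoyl)oxy]pentanoate (mixture of C3 epimers) | CC(C)(C)[Si](OC/C=C(/C)C2=CC(=O)[C@](C)(O2)[C@H](OC(C)=O)[C@@H](OC(=O)CC(C)C)C(O)C(=C)C(=O)OC)(c1ccccc1)c1ccccc1 | intermediate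
20 | methyl (4S,5R)-5-acetoxy-3-hydroxy-5-{(2R)-5-[(2Z)-4-hydroxybut-2-en-2-yl]-2-methyl-3-oxo-2,3-dihydrofuran-2-yl}-2-methylidene-4-[(3-methylbutanoyl)oxy]pentanoate (mixture of C3 epimers) | OC/C=C(/C)C1=CC(=O)[C@](C)(O1)[C@H](OC(C)=O)[C@@H](OC(=O)CC(C)C)C(O)C(=C)C(=O)OC | intermediate
21 | methyl (4S,5R)-5-acetoxy-3-hydroxy-5-{(2R)-2-methyl-3-oxo-5-[(2Z)-4-oxobut-2-en-2-yl]-2,3-dihydrofuran-2-yl}-2-methylidene-4-[(3-methylbutanoyl)oxy]pentanoate (mixture of C3 epimers) | O=C/C=C(/C)C1=CC(=O)[C@](C)(O1)[C@H](OC(C)=O)[C@@H](OC(=O)CC(C)C)C(O)C(=C)C(=O)OC | intermediate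
22 | methyl (2Z,4S,5R)-5-acetoxy-2-(bromomethyl)-5-{(2R)-2-methyl-3-oxo-5-[(2Z)-4-oxobut-2-en-2-yl]-2,3-dihydrofuran-2-yl}-4-[(3-methylbutanoyl)oxy]pent-2-enoate | O=C/C=C(/C)C1=CC(=O)[C@](C)(O1)[C@H](OC(C)=O)[C@@H](OC(=O)CC(C)C)/C=C(\CBr)C(=O)OC | intermediate
23 | allylchromium dichloride formed from 22 (CrCl2 group in place of Br) | O=C/C=C(/C)C1=CC(=O)[C@](C)(O1)[C@H](OC(C)=O)[C@@H](OC(=O)CC(C)C)/C=C(\C[Cr](Cl)Cl)C(=O)OC | intermediate
24 | methyl 2-[(6R,7S,8S,9R,10R)-9-acetoxy-6-hydroxy-4,10-dimethyl-8-[(3-methylbutanoyl)oxy]-1-oxo-3,10-epoxycyclodeca-2,4-dien-7-yl]prop-2-enoate (4Z; germacrane locants) | O[C@@H]1/C=C(/C)C2=CC(=O)[C@](C)(O2)[C@H](OC(C)=O)[C@@H](OC(=O)CC(C)C)[C@H]1C(=C)C(=O)OC | intermediate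
25 | (6R,7S,8S,9R,10R)-9-acetoxy-8-[(3-methylbutanoyl)oxy]-1-oxo-3,10-epoxygermacra-2,4(Z),11(13)-trien-12,6-olide (CNP0255553.1) | C=C1C(=O)O[C@@H]2/C=C(/C)C3=CC(=O)[C@](C)(O3)[C@H](OC(C)=O)[C@@H](OC(=O)CC(C)C)[C@@H]12 | target

**Step count and risks**

Total step count: 17. Longest linear sequence: 16 steps (steps 2 to 17, from compound 3); step 1 prepares alkyne 2 separately.

Steps most likely to fail:

1. Step 8 (Proposed new method). The weakly nucleophilic oxirane oxygen may add too slowly, so that gold-catalysed addition of acetic acid to the ynone, an acid-induced 1,2-acyl shift of the epoxy ketone, or acetal exchange take over. Fallback with known chemistry, setting out from 10 and returning at 13: Ti(OiPr)4-mediated opening of the 2,3-epoxy alcohol 10 with acetic acid, which is regioselective for the oxirane carbon remote from the carbinol (C9, inversion), should give (1R,2S,6Z)-8-[(tert-butyldiphenylsilyl)oxy]-1-[(4S)-2,2-dimethyl-1,3-dioxolan-4-yl]-2,3-dihydroxy-2,6-dimethyloct-6-en-4-yn-1-yl acetate F1. Selective MnO2 oxidation of its propargylic hydroxyl should give the α'-hydroxy ynone (1R,2R,6Z)-8-[(tert-butyldiphenylsilyl)oxy]-1-[(4S)-2,2-dimethyl-1,3-dioxolan-4-yl]-2-hydroxy-2,6-dimethyl-3-oxooct-6-en-4-yn-1-yl acetate F2. The established Ph3PAuNTf2-catalysed 5-endo-dig cyclisation of the tertiary hydroxyl onto the ynone then gives 13.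

2. Step 17. The allylation may pass through the wrong diastereomeric transition state (cis-lactone or C6 epimer), couple intermolecularly, or add to the furanone carbonyl. Fallback, setting out from 22 and returning at 24: the chromium-mediated ring closure is run without the acid treatment, and the hydroxy ester of undesired C6 configuration, methyl 2-[(6S,7S,8S,9R,10R)-9-acetoxy-6-hydroxy-4,10-dimethyl-8-[(3-methylbutanoyl)oxy]-1-oxo-3,10-epoxycyclodeca-2,4-dien-7-yl]prop-2-enoate F3, is isolated. Dess–Martin oxidation should give the C6 ketone methyl 2-[(7R,8S,9R,10R)-9-acetoxy-4,10-dimethyl-8-[(3-methylbutanoyl)oxy]-1,6-dioxo-3,10-epoxycyclodeca-2,4-dien-7-yl]prop-2-enoate F4. 1,2-Reduction from the less hindered face (NaBH4/CeCl3 or an oxazaborolidine-catalysed borane reduction) should then give the 6R alcohol 24, which lactonises with p-TsOH to 25. C6 is thus corrected after ring closure instead of being set in the C–C bond-forming event.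

3. Step 13. Hydride or vinyl transfer to the furanone carbonyl or the esters, or epimerisation and β-elimination of the α-acyloxy aldehyde, may erode the material. Fallback, setting out from 18 and returning at 22: Wittig olefination of 18 with methyl 3-[(tert-butyldimethylsilyl)oxy]-2-(triphenyl-λ5-phosphanylidene)propanoate should give methyl (2E,4S,5R)-5-acetoxy-2-{[(tert-butyldimethylsilyl)oxy]methyl}-5-[(2R)-5-{(2Z)-4-[(tert-butyldiphenylsilyl)oxy]but-2-en-2-yl}-2-methyl-3-oxo-2,3-dihydrofuran-2-yl]-4-[(3-methylbutanoyl)oxy]pent-2-enoate F5. HF·pyridine should remove both silyl groups to give methyl (2E,4S,5R)-5-acetoxy-2-(hydroxymethyl)-5-{(2R)-5-[(2Z)-4-hydroxybut-2-en-2-yl]-2-methyl-3-oxo-2,3-dihydrofuran-2-yl}-4-[(3-methylbutanoyl)oxy]pent-2-enoate F6. MnO2 should oxidise only the electron-rich (Z)-allylic alcohol at C6 to give methyl (2E,4S,5R)-5-acetoxy-2-(hydroxymethyl)-5-{(2R)-2-methyl-3-oxo-5-[(2Z)-4-oxobut-2-en-2-yl]-2,3-dihydrofuran-2-yl}-4-[(3-methylbutanoyl)oxy]pent-2-enoate F7. CBr4/PPh3 then converts the remaining primary allylic alcohol into bromide 22.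

Further compounds
F1 | step 8 | (1R,2S,6Z)-8-[(tert-butyldiphenylsilyl)oxy]-1-[(4S)-2,2-dimethyl-1,3-dioxolan-4-yl]-2,3-dihydroxy-2,6-dimethyloct-6-en-4-yn-1-yl acetate (C3 epimers) | CC(C)(C)[Si](OC/C=C(/C)C#CC(O)[C@](C)(O)[C@H](OC(C)=O)[C@@H]2COC(C)(C)O2)(c1ccccc1)c1ccccc1
F2 | step 8 | (1R,2R,6Z)-8-[(tert-butyldiphenylsilyl)oxy]-1-[(4S)-2,2-dimethyl-1,3-dioxolan-4-yl]-2-hydroxy-2,6-dimethyl-3-oxooct-6-en-4-yn-1-yl acetate | CC(C)(C)[Si](OC/C=C(/C)C#CC(=O)[C@](C)(O)[C@H](OC(C)=O)[C@@H]2COC(C)(C)O2)(c1ccccc1)c1ccccc1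
F3 | step 17 | methyl 2-[(6S,7S,8S,9R,10R)-9-acetoxy-6-hydroxy-4,10-dimethyl-8-[(3-methylbutanoyl)oxy]-1-oxo-3,10-epoxycyclodeca-2,4-dien-7-yl]prop-2-enoate | O[C@H]1/C=C(/C)C2=CC(=O)[C@](C)(O2)[C@H](OC(C)=O)[C@@H](OC(=O)CC(C)C)[C@H]1C(=C)C(=O)OC
F4 | step 17 | methyl 2-[(7R,8S,9R,10R)-9-acetoxy-4,10-dimethyl-8-[(3-methylbutanoyl)oxy]-1,6-dioxo-3,10-epoxycyclodeca-2,4-dien-7-yl]prop-2-enoate | O=C1/C=C(/C)C2=CC(=O)[C@](C)(O2)[C@H](OC(C)=O)[C@@H](OC(=O)CC(C)C)[C@H]1C(=C)C(=O)OC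
F5 | step 13 | methyl (2E,4S,5R)-5-acetoxy-2-{[(tert-butyldimethylsilyl)oxy]methyl}-5-[(2R)-5-{(2Z)-4-[(tert-butyldiphenylsilyl)oxy]but-2-en-2-yl}-2-methyl-3-oxo-2,3-dihydrofuran-2-yl]-4-[(3-methylbutanoyl)oxy]pent-2-enoate | CC(C)(C)[Si](OC/C=C(/C)C2=CC(=O)[C@](C)(O2)[C@H](OC(C)=O)[C@@H](OC(=O)CC(C)C)/C=C(\CO[Si](C)(C)C(C)(C)C)C(=O)OC)(c1ccccc1)c1ccccc1
F6 | step 13 | methyl (2E,4S,5R)-5-acetoxy-2-(hydroxymethyl)-5-{(2R)-5-[(2Z)-4-hydroxybut-2-en-2-yl]-2-methyl-3-oxo-2,3-dihydrofuran-2-yl}-4-[(3-methylbutanoyl)oxy]pent-2-enoate | OC/C=C(/C)C1=CC(=O)[C@](C)(O1)[C@H](OC(C)=O)[C@@H](OC(=O)CC(C)C)/C=C(\CO)C(=O)OC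
F7 | step 13 | methyl (2E,4S,5R)-5-acetoxy-2-(hydroxymethyl)-5-{(2R)-2-methyl-3-oxo-5-[(2Z)-4-oxobut-2-en-2-yl]-2,3-dihydrofuran-2-yl}-4-[(3-methylbutanoyl)oxy]pent-2-enoate | O=C/C=C(/C)C1=CC(=O)[C@](C)(O1)[C@H](OC(C)=O)[C@@H](OC(=O)CC(C)C)/C=C(\CO)C(=O)OC
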